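Late in this flask the question is how much of the electrophile charge still stands free, so we reckon one clock for it.

electrophile 0.17 M; free base 1.50 equiv (fed, over 8.0 min); gas 74 mM (held); time 1.5 h

    electrophile + nucleophile → acid set free + target (k1 = 0.30 /M/min)
    nucleophile + acid set free ⇌ protonated nucleophile, settled at all times (K2 = 52000 /M)
    acid set free + free base ⇌ salt of the base, settled at all times (K3 = 14000 /M)
    electrophile + target ⇌ idle adduct, settled at all times (K4 = 7.4 /M)
    electrophile + target → side product (k5 = 0.16 /M/min)
    gas ⇌ nucleophile, rate k6*(csat - [nucleophile]) (k6 = 1.7 /min, csat = 74 mM)

- a species is counted by the electrophile in it: one idle adduct or side product counts as two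
- amounts and yields of target count idle adduct too
- at the start none of nucleophile is dissolved
- in an amount of target, one idle adduct counts as one target
- what has gone from electrophile into another species counts as reacted, even if it can come back
- run time (flask): 1.5 h

- part of the electrophile that has reacted at 1.5 h
- share of the unused nucleophile that is free and not bound as protonated nucleophile, at 1.5 h

The transfer of gas takes 0.588 min, while the first step draws on nucleophile in 19.6 min at the charged electrophile, so we hold nucleophile at saturation. The first step is then pseudo-first-order in electrophile, and its clock, the time to fall by a factor e at saturated nucleophile, is 45.0 min. The run lasts 2.00 clocks, so counting the first step by itself we expect 86.4% of the charge reacted. The clock says nothing about fr.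

The forecast gave 90.9% (89.5% to 92.5%) and 52.5% (50.5% to 54.5%), on the ground that “dissolved nucleophile stays near saturation”, and its c stands above ours.

The flask gives 91.0% and 52.5%, with 9.0% of the electrophile left free, less than the 13.6% our clock leaves.

As a half-life our clock is 0.520 h, the same reckoning as the 0.52 h of electrophile by the first step at 1.50 h in this flask, and that is shorter than the 4.7 h of free target by the side reaction at that time. As charged, that target half-life was 0.42 h, and the flask ends with 51.3% target against 34.4% side product.

The clock contains no amount of electrophile, so for the flask with 0.68 M of electrophile it again gives 86.4% reacted. That flask computes to 93.3% reacted, with 32.4% target against 52.6% side product.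

All constants were chosen freely.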